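I start from the noon run, held against the plain case in which all lost starting material stands as target.

the same everywhere: starting material 0.20 M

| run | solid reagent | initiator | remark | time |
|---|---|---|---|---|
| dusk | 0.20 M | 4 mM | the very flask that is asked about, followed so far |  |
| noon | 0.20 M | 8 mM | run made earlier |  |
| flask | 0.200 M | 4.0 mM |  | 4.0 d |

- dusk (time / h: target / %, starting material / %): 1.50: 1.3, 97.6; 4.00: 1.0, 99.3; 8.00: 1.4, 96.9; 12.0: 5.1, 95.7; 15.0: 4.1, 96.2
- noon (time / d: target / %, starting material / %): 0.250: 2.1, 98.0; 0.625: 4.8, 93.8; 1.25: 7.1, 86.0; 2.08: 12.1, 75.8; 3.00: 13.2, 63.2

(each reading ± 1 percentage point)

- a species is counted by the starting material in it: one side product counts as two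
- given per volume of solution although it is solid: solid reagent
- steps under discussion: initiator -> 2 initiating radical; starting material + initiating radical -> chain carrier; partner + chain carrier -> target + initiating radical; 2 initiating radical -> ended chains; solid reagent <-> partner; starting material + target -> side product; partner + target -> over-reaction product
- at the start none of the solid reagent is in solution

- the target standing at 4.0 d, as a percentage of the starting material charged
- concentration of partner in solution at 4.0 d, in percent of saturation

At the last noon reading the loss is 36.8 % and the target 13.2 %, so the plain case fails. Each coupling to side product removes one starting material and one target, so loss is made plus coupled, and target is made minus coupled. The target made is therefore the mean of loss and target. I call that mean, in molar terms and averaged from the start, the feed v: 0.0167 M d⁻¹ at that reading. At the first noon reading it is 0.0164 M d⁻¹, so within the scatter v reads level while starting material falls. The dusk run gives 0.0126 M d⁻¹ at its last reading, a rough figure at that scatter, and I carry v unchanged to the asked flask.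

Now I run that flask slowly. At first no partner is dissolved, so the chain waits on the solid reagent. Through the middle I read dissolving as the rate-limiting step: partner is taken as it arrives, and I put it close to zero saturation. By the asked time v has delivered 0.0667 M, less than the solid charged. Late on, coupling grows: between the last noon readings it takes 0.0625 d⁻¹ of the charge, against a feed of 0.0833 d⁻¹, which is faster. So, going on from the last noon target with that gap, I expect about 15.3 % of target in the asked flask.

The forecast gives 10 % of target (8 % to 12 %) and partner at 85 % of saturation (50 % to 100 %), saying “Rate insensitivity suggests it stays near saturation, with solid still present.”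

The flask gives 14.4 % of target and partner at 0 % of saturation.

    initiator → 2 initiating radical (k = 1.15 × 10⁻⁵ min⁻¹)
    starting material + initiating radical → chain carrier (k = 16000 M⁻¹ min⁻¹)
    partner + chain carrier → target + initiating radical (k = 1.27 × 10⁵ M⁻¹ min⁻¹)
    2 initiating radical → ended chains (k = 2.60 × 10⁶ M⁻¹ s⁻¹)
    solid reagent ⇌ partner, rate k5*(cs5 - [partner]) while solid is left; crystals form when [partner] > cs5 (solubility = 0.0730 M, k = 1.50 × 10⁻⁴ min⁻¹)
    starting material + target → side product (k = 0.00244 M⁻¹ min⁻¹)
    partner + target → over-reaction product (k = 0.0127 M⁻¹ min⁻¹)

At the asked time partner stands at 1.83 × 10⁻⁷ M in the asked flask, and the solid gone is 0.0631 M, beside the 0.0667 M from v. The neighbour flask is charged with 0.050 M of starting material, and the same v over the same time gives 0.0667 M, more than that charge; its solid gone is 0.0588 M. In that neighbour partner stands at 0.0134 M, target reaches 46.1 %, and over-reaction product reaches 17.3 %.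

(All runs were computed with constants of no real substance, noise included.)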